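In the readings, half of the D I charged was not found as L or Z at 20.0 h, and I took that leftover as the number to watch.

- eta: D 10 mM; E 52 µM; J 32 µM; the very flask that is asked about, followed so far
- flask: D 10 mM; E 52 µM; J 32 µM; time 2.5 d

eta run (percent of the D charged)

| time / h | L / % | Z / % |
|---|---|---|
| 4.00 | 12 | 6 |
| 8.00 | 19 | 11 |
| 10.0 | 24 | 14 |
| 15.0 | 21 | 25 |
| 20.0 | 21 | 29 |

(readings scatter by 2 percentage points)



* concentration of L at 2.5 d, in mM
* concentration of Z at 2.5 d, in mM
* concentration of D at 2.5 d, in mM

I went through the givens in turn. The readings are percentages of the D charged, so an error in that charge carries straight into all the answers, and it must be known well. c_E and c_J stand as in the earlier run, so whatever they do is already in the readings. The time lies beyond the readings: 2.5 d is 3.00 times the run, so I needed to know how much more D goes after 20.0 h.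

I therefore counted turnovers. N, the turnover number, is the D lost per E charged, and the charge allows 192. The readings give:

N = 73.1 at 10.0 h, 88.5 at 15.0 h, 96.2 at 20.0 h

At 15.0 h the readings put N per hour since the start at 5.90 h⁻¹; I carry this pace. In the readings the second 10.0 h gave 0.316 of what the first gave. If each further stretch keeps that share, the stretches summed without end add 10.7, and I took that sum as my estimate of the tail up to 2.5 d:

N ≈ 107, so c_D ≈ 4.45 mM

The forecast gave 1.3 mM of L, 6.4 mM of Z and 2.3 mM of D, holding that “D loss is therefore slowing more than simple first-order decay predicts”. My count leaves more D than that.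

The flask gave 1.89 mM of L, 4.70 mM of Z and 3.42 mM of D.

    L ⇌ Z (K = 2.68, k = 2.79 × 10⁻⁵ s⁻¹)
    E + J ⇌ G (K = 11000 M⁻¹, k = 4.17 M⁻¹ s⁻¹)
    D + E ⇌ L + E, rate k3*[D]*[E] forward; the back reaction follows from the equilibrium constant (K = 0.580, k = 0.490 M⁻¹ s⁻¹)

The pace of this flask over 2.5 d was 2.11 h⁻¹, less than the 5.90 h⁻¹ I carried. The slowest mode at the asked time has a half-life of 0.554 d, short against 2.5 d, and at 25.0 d c_D stands at 3.19 mM. The same flask with 0.013 mM of E holds a quarter of the E, so my pace, run for 2.5 d, leaves it 54.0% of its D; it computes to 50.0%.

Readings and results are simulated with constants of no real substance; noise was put on by code.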